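**Plan**
- **Cuts:** the two silyl groups come off, the C6′ CH2OH goes back to an ethyl ester, and ring B goes back to a cyclohexenone. C1′–C6′ and C3′–C4′ are then cut together. The remaining cuts are O–C1′ (phenoxide + chloroacetone), C1–CO2H (aryl anion + chloroformate) and the benzylic C–CH2 bond of the C3 side chain (aldehyde + methallyl).
- **Enabling feature:** ring B has oxygen on C1′ and C2′, and its C2′ OH, C4′ CH3 and C6′ CH2OH are 1,3,5-related. C1′–C2′–C3′ is therefore the carbon chain of an aryloxyacetone, and C4′–C5′–C6′ plus the carboxyl carbon is a 4-oxopent-2-enoate.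
- **Forward order:** ring A is bought. It receives the side chain, then the carboxyl carbon between its two oxygens, then the acetonyl ether. Ring B is the only ring built; it is grown on the ether oxygen and aromatised afterwards, so the crowded diaryl ether is never made by aryl–O coupling.
- **Stereochemistry:** the single stereocentre (S, benzylic carbinol on C3) comes from a reagent-controlled methallylboration and is kept away from acid afterwards. The two ring B centres made in the annulation disappear on aromatisation.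

Key step: step 9

Remark: ring A is numbered from the carboxyl-bearing carbon (C1; OMe on C2, side chain on C3, ether O on C6). Ring B is numbered from the ether carbon (C1′). The carbinol carbon of the target SMILES is read as S. R* = (S)-1-(tert-butyldimethylsilyloxy)-3-methyl-3-(triethylsilyloxy)butyl. ArA = 2-carboxy-3-methoxy-4-R*-phenyl.

Step 1
Reactants: 1 4-hydroxy-2-methoxybenzaldehyde
Product: 2 2-methoxy-4-(methoxymethoxy)benzaldehyde
Conditions: MOMCl, iPr2NEt, CH2Cl2, 0 °C → rt
Reagents that add atoms: chloromethyl methyl ether COCCl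
Why: Williamson-type O-alkylation of the acidic para-formyl phenol gives an acetal ether that tolerates boranes, radicals and organolithiums and later acts as a directing group.

Step 2
Reactants: 2 2-methoxy-4-(methoxymethoxy)benzaldehyde
Product: 4 (S)-1-[2-methoxy-4-(methoxymethoxy)phenyl]-3-methylbut-3-en-1-ol, via diisopinocampheylborinate 3 (not isolated)
Conditions: CH2=C(CH3)CH2MgCl, (−)-Ipc2BOMe, Et2O, 0 °C → rt; 2, −78 °C; then NaOH, H2O2, 0 °C → rt
Reagents that add atoms: methallylmagnesium chloride CC(=C)C[Mg]Cl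
Why: Brown asymmetric methallylboration through a closed chair transition state, in which the reagent of the (+)-α-pinene series attacks the Si face of aromatic aldehydes (benzaldehyde gives the S carbinol) and so sets the only stereocentre of the target as S before alkaline peroxide cleaves borinate 3.

Step 3
Reactants: 4 (S)-1-[2-methoxy-4-(methoxymethoxy)phenyl]-3-methylbut-3-en-1-ol
Product: 5 (S)-1-[2-methoxy-4-(methoxymethoxy)phenyl]-3-methylbutane-1,3-diol
Conditions: Mn(dpm)3 (cat., dpm = dipivaloylmethanate), PhSiH3, O2 (1 atm), iPrOH, 0 °C → rt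
Reagents that add atoms: dioxygen O=O
Why: Mukaiyama hydration, in which hydrogen atom transfer from a manganese hydride to the CH2 terminus of the 1,1-disubstituted alkene gives the tertiary radical that O2 traps and the silane reduces to the Markovnikov alcohol, under neutral conditions that spare the benzylic carbinol and the MOM ether.

Step 4
Reactants: 5 (S)-1-[2-methoxy-4-(methoxymethoxy)phenyl]-3-methylbutane-1,3-diol
Product: 7 (S)-1-[1-(tert-butyldimethylsilyloxy)-3-methyl-3-(triethylsilyloxy)butyl]-2-methoxy-4-(methoxymethoxy)benzene, via mono-TBS ether 6 (not isolated)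
Conditions: TBSOTf (1.05 equiv), 2,6-lutidine, CH2Cl2, −78 °C; then TESOTf, −78 → 0 °C
Reagents that add atoms: tert-butyldimethylsilyl triflate CC(C)(C)[Si](C)(C)OS(=O)(=O)C(F)(F)F; triethylsilyl triflate CC[Si](CC)(CC)OS(=O)(=O)C(F)(F)F
Why: Sequential silyl triflate silylation, in which TBSOTf at −78 °C takes only the secondary benzylic hydroxyl (6), the smaller TESOTf then caps the tertiary hydroxyl, and the lutidine buffer keeps the ionisable benzylic C–O bond and the S centre intact.

Step 5
Reactants: 7 (S)-1-[1-(tert-butyldimethylsilyloxy)-3-methyl-3-(triethylsilyloxy)butyl]-2-methoxy-4-(methoxymethoxy)benzene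
Product: 9 allyl 2-methoxy-6-(methoxymethoxy)-3-R*-benzoate, via aryllithium 8 (not isolated)
Conditions: n-BuLi, THF, −20 → 0 °C; ClCO2CH2CH=CH2, −78 °C → rt
Reagents that add atoms: allyl chloroformate C=CCOC(=O)Cl
Why: Directed ortho metalation at the one ring position flanked by two coordinating oxygens (the methoxy group and the MOM acetal), followed by acylation of aryllithium 8 with the chloroformate to an ester too hindered for a second addition.

Step 6
Reactants: 9 allyl 2-methoxy-6-(methoxymethoxy)-3-R*-benzoate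
Product: 11 allyl 6-hydroxy-2-methoxy-3-R*-benzoate, via aryl trimethylsilyl ether 10 (not isolated)
Conditions: TMSOTf, 2,2′-bipyridyl, CH2Cl2, 0 °C → rt; then H2O
Reagents that add atoms: none
Why: MOM cleavage with the silyl triflate–2,2′-bipyridyl pair, a known non-acidic method that turns the aryl acetal into aryl silyl ether 10 and a bipyridinium salt, both hydrolysed by water, so no free acid reaches the TBS and TES ethers or the benzylic centre.

Step 7
Reactants: 11 allyl 6-hydroxy-2-methoxy-3-R*-benzoate; 12 1-chloropropan-2-one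
Product: 13 allyl 2-methoxy-6-(2-oxopropoxy)-3-R*-benzoate
Conditions: K2CO3, KI (cat.), acetone, 50 °C
Reagents that add atoms: none
Why: Williamson ether synthesis (SN2 with iodide assistance) of a salicylate-type phenoxide with an α-halo ketone, which attaches the hindered ether oxygen to C1′ while the weak base keeps cyclisation of the ketone enolate onto the ester slow.

Step 8
Reactants: 13 allyl 2-methoxy-6-(2-oxopropoxy)-3-R*-benzoate
Product: 14 2-methoxy-6-(2-oxopropoxy)-3-R*-benzoic acid
Conditions: Pd(PPh3)4 (cat.), morpholine, THF, rt; pH 4 buffer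
Reagents that add atoms: none
Why: Tsuji–Trost deallylation, in which zerovalent palladium ionises the ester at the allyl carbon, far from the hindered carbonyl, and morpholine traps the π-allyl complex without touching the ketone or the silyl ethers.

Step 9
Reactants: 14 2-methoxy-6-(2-oxopropoxy)-3-R*-benzoic acid; 15 ethyl (E)-4-oxopent-2-enoate
Product: 18 ethyl 2-(ArA-oxy)-5-methyl-3-oxocyclohex-4-ene-1-carboxylate (diastereomer mixture at C1′ and C6′), via Michael adduct 16 (not isolated), via ketol 17 (not isolated)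
Conditions: Cs2CO3 (2.2 equiv), MeCN, 0 °C, slow addition of 15 (1.1 equiv); rt; then 50 °C; cold citric acid work-up
Reagents that add atoms: none
Why: Cs2CO3 first converts 14 into its caesium carboxylate and then enolises the ketone at C1′, the CH2 made most acidic by the aryloxy oxygen, and this enolate adds to C2 of 15, the carbon β to the stronger acceptor (the ketone), which forms C1′–C6′ and leaves the ester on C6′ (adduct 16). On warming, the C3′ methyl enolate of 16 attacks the C4′ ketone in a 6-(enolendo)-exo-trig aldol addition (ketol 17), and E1cB loss of water gives enone 18, so ring B closes through C3′–C4′. The closest known chemistry is the Robinson-type Michael–aldol [3+3] annulation of α-aryloxy and α-alkoxy methyl ketones with enones, and the direction of closure follows 3-branched heptane-2,6-diones, which condense at their unhindered carbonyl (the piperitone pattern). Three selectivities are needed: donor site (C1′ over C3′, secured by the aryloxy group), acceptor site (C2 over C3 of 15, secured by ketone over ester) and aldol direction (C3′ onto C4′ rather than the acceptor methyl onto C2′, secured by the branched C1′ and its 2,6-disubstituted aryloxy group beside C2′). The new stereocentres C1′ and C6′ are left uncontrolled, are epimerisable and become sp2 in step 10, while the remote S carbinol carbon carries no acidic hydrogen and is untouched. The carboxylate form removes the electrophile for a Dieckmann-type attack of C1′ on the C1 carbonyl and makes the ring A phenoxide a poorer leaving group for β-elimination from C6′.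

Step 10
Reactants: 18 ethyl 2-(ArA-oxy)-5-methyl-3-oxocyclohex-4-ene-1-carboxylate
Product: 21 ethyl 2-(ArA-oxy)-3-hydroxy-5-methylbenzoate, via bis-silylated dienol ether 19 (not isolated), via cross-conjugated dienone 20 (not isolated)
Conditions: TMSOTf, Et3N, CH2Cl2, 0 °C; evaporate; Pd(OAc)2 (1.2 equiv), MeCN, rt; pH 5 buffer
Reagents that add atoms: none
Why: Saegusa–Ito dehydrogenation, in which soft enolisation silylates the ketone towards the acidic C1′–H and the acid as its TMS ester (19), divalent palladium forms the oxa-π-allyl complex, and β-hydride elimination of C6′–H gives dienone 20, which tautomerises at once to the phenol in a nearly neutral medium that spares the silyl ethers.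

Step 11
Reactants: 21 ethyl 2-(ArA-oxy)-3-hydroxy-5-methylbenzoate
Product: 22 6-[2-hydroxy-6-(hydroxymethyl)-4-methylphenoxy]-2-methoxy-3-R*-benzoic acid
Conditions: LiN(SiMe3)2 (2.1 equiv), THF, 0 °C; LiBH4, THF, 0 → 45 °C; aq. NH4Cl
Reagents that add atoms: none
Why: Chemoselective borohydride reduction, in which acid and phenol are first stored as lithium salts so that no borane is released, and LiBH4 then reduces the ethyl ester to the primary alcohol while the di-ortho-substituted carboxylate accepts no hydride.

Step 12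
Reactants: 22 6-[2-hydroxy-6-(hydroxymethyl)-4-methylphenoxy]-2-methoxy-3-R*-benzoic acid
Product: 23 3-[(S)-1,3-dihydroxy-3-methylbutyl]-6-[2-hydroxy-6-(hydroxymethyl)-4-methylphenoxy]-2-methoxybenzoic acid (CNP0452050.2)
Conditions: HF·pyridine, pyridine, THF, 0 °C → rt
Reagents that add atoms: none
Why: Fluoride-driven desilylation, in which pyridine-buffered HF removes the TBS and TES groups without ionising the electron-rich benzylic carbinol, so the S configuration is retained.

**Compound list**
1 | 4-hydroxy-2-methoxybenzaldehyde | COc1cc(O)ccc1C=O | starting material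
2 | 2-methoxy-4-(methoxymethoxy)benzaldehyde | COCOc1ccc(C=O)c(OC)c1 | intermediate
3 | diisopinocampheylborinate of alcohol 4 | COCOc1ccc([C@@H](OB([C@@H]2C[C@@H]3C[C@H]([C@H]2C)C3(C)C)[C@@H]2C[C@@H]3C[C@H]([C@H]2C)C3(C)C)CC(C)=C)c(OC)c1 | intermediate
4 | (S)-1-[2-methoxy-4-(methoxymethoxy)phenyl]-3-methylbut-3-en-1-ol | COCOc1ccc([C@@H](O)CC(C)=C)c(OC)c1 | intermediate
5 | (S)-1-[2-methoxy-4-(methoxymethoxy)phenyl]-3-methylbutane-1,3-diol | COCOc1ccc([C@@H](O)CC(C)(C)O)c(OC)c1 | intermediate
6 | (S)-4-(tert-butyldimethylsilyloxy)-4-[2-methoxy-4-(methoxymethoxy)phenyl]-2-methylbutan-2-ol | COCOc1ccc([C@@H](O[Si](C)(C)C(C)(C)C)CC(C)(C)O)c(OC)c1 | intermediate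
7 | (S)-1-[1-(tert-butyldimethylsilyloxy)-3-methyl-3-(triethylsilyloxy)butyl]-2-methoxy-4-(methoxymethoxy)benzene | COCOc1ccc([C@@H](O[Si](C)(C)C(C)(C)C)CC(C)(C)O[Si](CC)(CC)CC)c(OC)c1 | intermediate
8 | aryllithium of 7, lithium between OMe and OMOM | COCOc1ccc([C@@H](O[Si](C)(C)C(C)(C)C)CC(C)(C)O[Si](CC)(CC)CC)c(OC)c1[Li] | intermediate
9 | allyl 2-methoxy-6-(methoxymethoxy)-3-R*-benzoate | C=CCOC(=O)c1c(OCOC)ccc([C@@H](O[Si](C)(C)C(C)(C)C)CC(C)(C)O[Si](CC)(CC)CC)c1OC | intermediate
10 | allyl 2-methoxy-3-R*-6-(trimethylsilyloxy)benzoate | C=CCOC(=O)c1c(O[Si](C)(C)C)ccc([C@@H](O[Si](C)(C)C(C)(C)C)CC(C)(C)O[Si](CC)(CC)CC)c1OC | intermediate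
11 | allyl 6-hydroxy-2-methoxy-3-R*-benzoate | C=CCOC(=O)c1c(O)ccc([C@@H](O[Si](C)(C)C(C)(C)C)CC(C)(C)O[Si](CC)(CC)CC)c1OC | intermediate
12 | 1-chloropropan-2-one | CC(=O)CCl | starting material
13 | allyl 2-methoxy-6-(2-oxopropoxy)-3-R*-benzoate | C=CCOC(=O)c1c(OCC(C)=O)ccc([C@@H](O[Si](C)(C)C(C)(C)C)CC(C)(C)O[Si](CC)(CC)CC)c1OC | intermediate
14 | 2-methoxy-6-(2-oxopropoxy)-3-R*-benzoic acid | OC(=O)c1c(OCC(C)=O)ccc([C@@H](O[Si](C)(C)C(C)(C)C)CC(C)(C)O[Si](CC)(CC)CC)c1OC | intermediate
15 | ethyl (E)-4-oxopent-2-enoate | CCOC(=O)/C=C/C(C)=O | starting material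
16 | ethyl 2-[1-(ArA-oxy)-2-oxopropyl]-4-oxopentanoate (diastereomer mixture) | CCOC(=O)C(CC(C)=O)C(Oc1ccc([C@@H](O[Si](C)(C)C(C)(C)C)CC(C)(C)O[Si](CC)(CC)CC)c(OC)c1C(=O)O)C(C)=O | intermediate
17 | ethyl 2-(ArA-oxy)-5-hydroxy-5-methyl-3-oxocyclohexane-1-carboxylate (diastereomer mixture) | CCOC(=O)C1CC(C)(O)CC(=O)C1Oc1ccc([C@@H](O[Si](C)(C)C(C)(C)C)CC(C)(C)O[Si](CC)(CC)CC)c(OC)c1C(=O)O | intermediate
18 | ethyl 2-(ArA-oxy)-5-methyl-3-oxocyclohex-4-ene-1-carboxylate (diastereomer mixture at C1′ and C6′) | CCOC(=O)C1CC(C)=CC(=O)C1Oc1ccc([C@@H](O[Si](C)(C)C(C)(C)C)CC(C)(C)O[Si](CC)(CC)CC)c(OC)c1C(=O)O | intermediate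
19 | trimethylsilyl ester and C2′ trimethylsilyl dienol ether of 18 (C1′=C2′ and C3′=C4′) | CCOC(=O)C1CC(C)=CC(O[Si](C)(C)C)=C1Oc1ccc([C@@H](O[Si](C)(C)C(C)(C)C)CC(C)(C)O[Si](CC)(CC)CC)c(OC)c1C(=O)O[Si](C)(C)C | intermediate
20 | cyclohexa-2,5-dienone (C1′=C6′ and C3′=C4′, C5′ as CH2), ring A acid as trimethylsilyl ester | CCOC(=O)C1=C(Oc2ccc([C@@H](O[Si](C)(C)C(C)(C)C)CC(C)(C)O[Si](CC)(CC)CC)c(OC)c2C(=O)O[Si](C)(C)C)C(=O)C=C(C)C1 | intermediate
21 | ethyl 2-(ArA-oxy)-3-hydroxy-5-methylbenzoate | CCOC(=O)c1cc(C)cc(O)c1Oc1ccc([C@@H](O[Si](C)(C)C(C)(C)C)CC(C)(C)O[Si](CC)(CC)CC)c(OC)c1C(=O)O | intermediate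
22 | 6-[2-hydroxy-6-(hydroxymethyl)-4-methylphenoxy]-2-methoxy-3-R*-benzoic acid | COc1c([C@@H](O[Si](C)(C)C(C)(C)C)CC(C)(C)O[Si](CC)(CC)CC)ccc(Oc2c(O)cc(C)cc2CO)c1C(=O)O | intermediate
23 | 3-[(S)-1,3-dihydroxy-3-methylbutyl]-6-[2-hydroxy-6-(hydroxymethyl)-4-methylphenoxy]-2-methoxybenzoic acid | COc1c([C@@H](O)CC(C)(C)O)ccc(Oc2c(O)cc(C)cc2CO)c1C(=O)O | target

**Step count**
- Total step count: 12.
- Longest linear sequence: 12 steps (1 → 23). Compounds 12 and 15 are bought.

**Steps most likely to fail**

1. **Step 9.**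
   - **What may go wrong:** the aldol condensation may run in the wrong direction (the acceptor methyl onto C2′). The ring A phenoxide may be lost by β-elimination once C6′ is deprotonated. The acceptor may oligomerise under base.
   - **Fallback:** it sets out from 14 and comes back at 18.
     - The caesium salt of 14 is annulated in the same way with ethyl (E)-4-oxobut-2-enoate. Its aldehyde has no second enolisable methyl, so only C3′ can close onto C4′. This gives ethyl 2-(ArA-oxy)-3-oxocyclohex-4-ene-1-carboxylate F1.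
     - The lithium carboxylate of F1 takes up Me2CuLi at C4′ in the presence of TMSCl and gives the silyl enol ether silyl ester F2.
     - Pd(OAc)2 in MeCN (Saegusa–Ito) restores the C3′=C4′ double bond, which now carries the methyl group. Aqueous work-up gives 18.

2. **Step 10.**
   - **What may go wrong:** palladation at the fully substituted C1′ may be slow. Protodesilylation may return the enone. The aryloxy group may be lost during enol silylation.
   - **Fallback:** it sets out from 14 and comes back at 21. It removes the dehydrogenation by raising the oxidation level of the acceptor.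
     - Lithiated ethyl propiolate and acetaldehyde give ethyl 4-hydroxypent-2-ynoate F3, and MnO2 oxidises it to ethyl 4-oxopent-2-ynoate F4.
     - Cs2CO3-mediated addition of C1′ of 14 to C2 of F4 gives the enedione F5.
     - The C3′ methyl of F5 condenses onto C4′, and loss of water with enolisation leads straight to 21 without an oxidant.

3. **Step 5.**
   - **What may go wrong:** metalation may occur at C5, next to the MOM ether only. Deprotonation of the benzylic C–H may occur, with silyl migration and erosion of the stereocentre.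
   - **Fallback:** it sets out from 2 and comes back at 8. The site is fixed by halogen–metal exchange instead of deprotonation.
     - Lithium N-methylpiperazide adds to 2 and gives the α-amino alkoxide F6, which masks the carbonyl.
     - n-BuLi metalates this small, silyl-free substrate between the two oxygens. I2 and aqueous work-up give 3-iodo-2-methoxy-4-(methoxymethoxy)benzaldehyde F7, whose regiochemistry can be secured at the outset.
     - The operations of steps 2 to 4 convert F7 into the homoallylic alcohol F8, the diol F9 and the bis-silyl ether F10.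
     - Iodine–lithium exchange (n-BuLi, THF, −78 °C) outruns any deprotonation and gives 8, which is quenched with allyl chloroformate as in step 5.

**Further compounds**
F1 | step 9 | ethyl 2-(ArA-oxy)-3-oxocyclohex-4-ene-1-carboxylate (diastereomer mixture) | CCOC(=O)C1CC=CC(=O)C1Oc1ccc([C@@H](O[Si](C)(C)C(C)(C)C)CC(C)(C)O[Si](CC)(CC)CC)c(OC)c1C(=O)O
F2 | step 9 | ethyl 2-(aryloxy)-5-methyl-3-(trimethylsilyloxy)cyclohex-3-ene-1-carboxylate, ring A acid as trimethylsilyl ester (diastereomer mixture) | CCOC(=O)C1CC(C)C=C(O[Si](C)(C)C)C1Oc1ccc([C@@H](O[Si](C)(C)C(C)(C)C)CC(C)(C)O[Si](CC)(CC)CC)c(OC)c1C(=O)O[Si](C)(C)C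
F3 | step 10 | ethyl 4-hydroxypent-2-ynoate (racemic) | CCOC(=O)C#CC(C)O
F4 | step 10 | ethyl 4-oxopent-2-ynoate | CCOC(=O)C#CC(C)=O
F5 | step 10 | ethyl 2-[1-(ArA-oxy)-2-oxopropyl]-4-oxopent-2-enoate (alkene isomer mixture) | CCOC(=O)C(=CC(C)=O)C(Oc1ccc([C@@H](O[Si](C)(C)C(C)(C)C)CC(C)(C)O[Si](CC)(CC)CC)c(OC)c1C(=O)O)C(C)=O
F6 | step 5 | lithium [2-methoxy-4-(methoxymethoxy)phenyl](4-methylpiperazin-1-yl)methanolate | COCOc1ccc(C([O-])N2CCN(C)CC2)c(OC)c1.[Li+]
F7 | step 5 | 3-iodo-2-methoxy-4-(methoxymethoxy)benzaldehyde | COCOc1ccc(C=O)c(OC)c1I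
F8 | step 5 | (S)-1-[3-iodo-2-methoxy-4-(methoxymethoxy)phenyl]-3-methylbut-3-en-1-ol | COCOc1ccc([C@@H](O)CC(C)=C)c(OC)c1I
F9 | step 5 | (S)-1-[3-iodo-2-methoxy-4-(methoxymethoxy)phenyl]-3-methylbutane-1,3-diol | COCOc1ccc([C@@H](O)CC(C)(C)O)c(OC)c1I
F10 | step 5 | 2-iodo-3-methoxy-1-(methoxymethoxy)-4-R*-benzene | COCOc1ccc([C@@H](O[Si](C)(C)C(C)(C)C)CC(C)(C)O[Si](CC)(CC)CC)c(OC)c1I
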